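**Numbering.** Cembrane numbering is used for the skeleton: C1–C14 form the carbocycle, C1=C15 is the alkene shared with the heterocycle, C2 is the ring OCH, C16 the ring OCH2, C17 the CH2OAc, and C18, C19, C20 are the methyls on C4, C8, C12. Compounds 1–22 are defined in the steps and listed after them.

## Analysis of the target

Lobophynin B is a cembranoid: a 14-membered carbocycle fused along C1–C2 to a 2,5-dihydrofuran (O, C2, C1, C15, C16) and along C7–C8 to an oxirane. It carries two E trisubstituted alkenes (C3=C4 and C11=C12), a tetrasubstituted alkene (C1=C15) common to both rings, and an acetoxymethyl group (C17) on C15. The three stereocentres are all R. C7 and C8 belong to one trans-epoxide, whose relative configuration derives from an E alkene. C2 is separated from them by the C3=C4 alkene and two methylenes, so it needs control of its own. The sensitive groups are the trisubstituted epoxide (acid, Lewis acid), the doubly allylic C2–O bond (ionisation) and the primary allylic acetate. The difficulties are the entropic cost of the 14-membered ring, the remote C2 centre, and the two oxygenated carbons C16 and C17 on C15, which differ only in that one of them is in the ring. The strategy rests on the C2–C3=C4(C18) unit: C2 sits on an E alkene whose methyl C18 is cis to it, which is the pattern left by syn addition of a carbonyl carbon and a methyl group across a terminal alkyne C3≡C4.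

## Retrosynthetic reasoning

**22 back to 19 and 18.** The acetate C–O bond at C17 and the ring O–C16 bond are cut together. In triol 19 the two hydroxymethyl groups on C15 are constitutionally equivalent, and only the one cis to C2 can be reached by the C2 oxygen. Activating both (bis-mesylate 20) therefore lets ring closure pick C16 (mesylate 21) and leaves C17 for acetate. No earlier step has to tell C16 from C17, and the C1=C15 alkene never has a geometry to control. Triol 19 comes from the bis-silyl ether 18 by fluoride.

**18 back to 17 (key disconnection).** C2–C3 and C4–C18 are cut. This is the one place where ring closure, the E trisubstituted alkene, the methyl C18 and the C2 stereocentre can all be made in one operation. It leaves the open-chain ynal 17, whose two ends (aldehyde and terminal alkyne) are neutral groups that coexist with the epoxide. The forward reaction must join C2 to the unsubstituted alkyne carbon (endo closure), deliver methyl to C4 on the same side, attack the aldehyde and not the enal β-carbon, and select the 2R face.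

**17 back to 14 and 5.** After the alkyne is masked as its silyl derivative 16, the sp2–sp3 bond C1–C14 is cut. This divides the molecule into a symmetric three-carbon head 5, which already carries the aldehyde and both arms, and the terpenoid chain 14, whose terminal alkene becomes the C14 nucleophile through alkylborane 15. The tetrasubstituted enal arrives complete, so no redox or protecting-group change separates the coupling from the key step.

**5 back to 1.** The head is traced through dibromoalkene 3 and ketone 2 to dihydroxyacetone 1. Because both substituents on C15 are the same, the olefination and the bromine–lithium exchange (via 4) raise no question of geometry.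

**14 back to 11 and 12.** The C5–C6 bond is cut next to the epoxide. The hydroxyl of epoxy alcohol 11 becomes the leaving group (triflate 13) and lithiated 12 supplies C3–C5 with the alkyne already masked. The hydroxyl that directs the epoxidation is thus reused as the handle for chain extension.

**11 back to 10.** The two epoxide C–O bonds are cut. The allylic alcohol 10 has the geraniol skeleton, and reagent-controlled epoxidation sets C7 and C8 together.

**10 back to 6.** The C13=C14 bond is cut (one-carbon Wittig on enal 8, then acetate removal from 9), and the C13 oxygen is traced to allylic oxidation of geranyl acetate 6 through alcohol 7. The terminal E-methyl of 6 is the only position this oxidation touches, and the E geometry of C11=C12 is taken over unchanged from the starting material.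

## Alternatives that were turned down

**Alternative 1:** Allenol oxypalladation–carbonylation.
- **Disconnection and key step:** The O–C16 and C15–C17 bonds are cut, leading to the macrocyclic allenol A2 (C1=C15=C16 allene, free C2 hydroxyl). Forward, PdCl2(MeCN)2 with CO, methanol and benzoquinone would add the C2 oxygen to the allene terminus C16, and the C15–Pd bond would take up CO to give ester A1.
- **For:** It builds the heterocycle and introduces C17 in one step and tells C16 from C17 by mechanism. On that point it is stronger than the chosen endgame, which needs a bis-sulfonate and selectivity against the C2 hydroxyl.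
- **Against:** A2 already contains the 14-membered ring, the C2 centre and the C3=C4 alkene, so the alternative leaves the main problem, the macrocyclisation, unsolved. Divalent palladium chloride is an electrophile toward the trisubstituted epoxide and the two trisubstituted alkenes. A1 still needs hydride reduction of a conjugated ester beside the epoxide and an acetylation.
- **Comparison:** The chosen strategy instead closes the ring, forms C2–C3, places C18 and sets C2 in one step, and its endgame uses only base-mediated substitutions.

**Alternative 2:** Sulfone carbanion macrocyclisation.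
- **Disconnection and key step:** The C9–C10 bond is cut to the seco iodide–sulfone A4. KN(SiMe3)2 would deprotonate the allylic sulfone at C10 and the carbanion would displace iodide at C9 to give the macrocyclic sulfone A3.
- **For:** Carbanion alkylation is the best-established way to close cembrane rings, and all stereocentres and the dihydrofuran are fixed before ring closure. On precedent for the ring closure and certainty of the C2 configuration it is stronger than the chosen key step.
- **Against:** C9 is attached to the fully substituted epoxide carbon C8, so the displacement is hindered, and an α-iodo epoxide offers a strong base the competing attack at iodine or at the epoxide with fragmentation. The sulfone must afterwards be removed reductively from an allylic position in the presence of the epoxide, with risk of C11=C12 migration. A4 requires the dihydrofuran, C2 and the C3=C4 alkene to be built in open-chain form, which lengthens the linear sequence.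
- **Comparison:** The chosen strategy has no auxiliary group to remove and creates alkene and stereocentre during ring closure, from a precursor reached in ten steps.

**Alternative 3:** B-alkyl Suzuki macrocyclisation onto an iodobutenolide.
- **Disconnection and key step:** The C1–C14 bond is cut to the seco iodobutenolide A6. 9-BBN would hydroborate the terminal C13=C14 alkene, and Pd(dppf)Cl2 with Cs2CO3 would couple the C14 borane with the C1 iodide to give the macrocyclic butenolide A5.
- **For:** The coupling is a proven macrocyclisation; the butenolide tells C16 (carbonyl) from C17 from the start; C2 can be set early on a small fragment. On these points it is as strong as or stronger than the chosen route.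
- **Against:** In A5 and A6 the C2 hydrogen is the γ-hydrogen of a butenolide and is also allylic to C3=C4, so the basic coupling conditions threaten epimerisation through the hydroxyfuran anion. Converting the C16 lactone carbonyl to the ring CH2 requires hydride reduction to a lactol and then Lewis-acid-mediated deoxygenation. That lactol loses water to an aromatic furan, which destroys C2, and the Lewis acid endangers the epoxide.
- **Comparison:** The chosen route makes the same C1–C14 bond by the same reaction type, but between two fragments (step 9) on an open-chain bromoenal that has no acidic stereocentre. C16 is kept at the alcohol oxidation level throughout.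

Key step: step 11

Assumption: the sense of induction of a C2-symmetric imidazolinylidene in this methylative ring closure cannot be derived from structure; the (4R,5R) ligand is written in step 11 and its (4S,5S) antipode would be used instead if that one proves to be matched to the 2R face.

## Route

**Step 1**
Reactants: 1 1,3-dihydroxyacetone (commercial as its dimer)
Product: 2 1,3-bis[(tert-butyldimethylsilyl)oxy]propan-2-one
Conditions: t-BuMe2SiCl, imidazole, DMF, rt
Reagents that add atoms: tert-butyldimethylsilyl chloride, CC(C)(C)[Si](C)(C)Cl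
Why: Standard silylation of two primary hydroxyls; the dimer reverts to the monomeric ketone under these conditions, and the two identical silyl ethers later become the two arms on C15.

**Step 2**
Reactants: 2 1,3-bis[(tert-butyldimethylsilyl)oxy]propan-2-one
Product: 3 1,1-dibromo-3-[(tert-butyldimethylsilyl)oxy]-2-{[(tert-butyldimethylsilyl)oxy]methyl}prop-1-ene
Conditions: CBr4, PPh3, CH2Cl2, 0 °C → reflux
Reagents that add atoms: carbon tetrabromide, BrC(Br)(Br)Br
Why: Ramirez gem-dibromoolefination (Wittig reaction of Ph3P=CBr2); the ketone is activated by two α-oxygen substituents and is symmetric, so no alkene geometry arises.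

**Step 3**
Reactants: 3 1,1-dibromo-3-[(tert-butyldimethylsilyl)oxy]-2-{[(tert-butyldimethylsilyl)oxy]methyl}prop-1-ene
Product: 5 2-bromo-4-[(tert-butyldimethylsilyl)oxy]-3-{[(tert-butyldimethylsilyl)oxy]methyl}but-2-enal, via bromo(lithio)alkene 4 (not isolated)
Conditions: n-BuLi (1.0 equiv), THF/Et2O, −100 °C; DMF, −100 → −40 °C; aq NH4Cl
Reagents that add atoms: N,N-dimethylformamide, CN(C)C=O
Why: Bromine–lithium exchange on a 1,1-dibromoalkene gives a 1-bromo-1-lithioalkene that persists at −100 °C and is formylated by DMF; the two bromines are equivalent, so only one α-bromo enal can form.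

**Step 4**
Reactants: 6 geranyl acetate [(2E)-3,7-dimethylocta-2,6-dien-1-yl acetate]
Product: 8 (2E,6E)-3,7-dimethyl-8-oxoocta-2,6-dien-1-yl acetate, via allylic alcohol 7 (not isolated)
Conditions: SeO2 (cat.), t-BuOOH, CH2Cl2, rt; crude, then MnO2, CH2Cl2, rt
Reagents that add atoms: selenium dioxide, O=[Se]=O (catalytic oxygen carrier); tert-butyl hydroperoxide, CC(C)(C)OO
Why: Allylic oxidation by SeO2 (ene reaction, then [2,3]-shift) is selective for the E-methyl of the distal alkene because the C2=C3 alkene is deactivated by the allylic acetate; MnO2 then takes the allylic alcohol, together with any aldehyde already present, to the single E-enal.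

**Step 5**
Reactants: 8 (2E,6E)-3,7-dimethyl-8-oxoocta-2,6-dien-1-yl acetate
Product: 9 (2E,6E)-3,7-dimethylnona-2,6,8-trien-1-yl acetate
Conditions: Ph3PCH3Br, NaN(SiMe3)2, THF, 0 °C; then 8, −78 → 0 °C
Reagents that add atoms: methyltriphenylphosphonium bromide, C[P+](c1ccccc1)(c1ccccc1)c1ccccc1.[Br-]
Why: Wittig methylenation; the aldehyde reacts far faster than the acetate and the existing E alkene is untouched, so the new terminal carbon (the future C14) is installed as part of a diene.

**Step 6**
Reactants: 9 (2E,6E)-3,7-dimethylnona-2,6,8-trien-1-yl acetate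
Product: 10 (2E,6E)-3,7-dimethylnona-2,6,8-trien-1-ol
Conditions: K2CO3, MeOH, rt
Reagents that add atoms: none
Why: Base-catalysed transesterification of the acetate; nothing else in the molecule is base-sensitive.

**Step 7**
Reactants: 10 (2E,6E)-3,7-dimethylnona-2,6,8-trien-1-ol
Product: 11 {(2R,3R)-3-methyl-3-[(3E)-4-methylhexa-3,5-dien-1-yl]oxiran-2-yl}methanol
Conditions: Ti(Oi-Pr)4 (10 mol %), D-(−)-diethyl tartrate (12 mol %), t-BuOOH, 4 Å molecular sieves, CH2Cl2, −20 °C
Reagents that add atoms: tert-butyl hydroperoxide, CC(C)(C)OO
Why: Sharpless asymmetric epoxidation; titanium binds the allylic hydroxyl, so only the C2=C3 alkene reacts and the diene is left alone, and the D-(−)-tartrate directs oxygen to the face that gives the (2R,3R)-epoxy alcohol, which fixes C7 and C8 of the target (L-tartrate would give the antipode).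

**Step 8**
Reactants: 11 {(2R,3R)-3-methyl-3-[(3E)-4-methylhexa-3,5-dien-1-yl]oxiran-2-yl}methanol; 12 1-(trimethylsilyl)propyne
Product: 14 trimethyl(4-{(2R,3R)-3-methyl-3-[(3E)-4-methylhexa-3,5-dien-1-yl]oxiran-2-yl}but-1-yn-1-yl)silane, via epoxy triflate 13 (not isolated)
Conditions: (CF3SO2)2O, 2,6-lutidine, CH2Cl2, −78 °C; crude triflate in THF added to 12/n-BuLi (THF, −78 → −20 °C, recooled), −78 °C
Reagents that add atoms: none
Why: A primary triflate is displaced by the propargylic carbon of lithiated 12 at −78 °C much faster than the trisubstituted epoxide is opened (alkylation of an organolithium by an epoxy triflate); no bond to C7 or C8 is broken, so both stereocentres are retained.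

**Step 9**
Reactants: 14 trimethyl(4-{(2R,3R)-3-methyl-3-[(3E)-4-methylhexa-3,5-dien-1-yl]oxiran-2-yl}but-1-yn-1-yl)silane; 5 2-bromo-4-[(tert-butyldimethylsilyl)oxy]-3-{[(tert-butyldimethylsilyl)oxy]methyl}but-2-enal
Product: 16 (5E)-2-{1,3-bis[(tert-butyldimethylsilyl)oxy]propan-2-ylidene}-5-methyl-8-{(2R,3R)-2-methyl-3-[4-(trimethylsilyl)but-3-yn-1-yl]oxiran-2-yl}oct-5-enal, via alkylborane 15 (not isolated)
Conditions: 9-borabicyclo[3.3.1]nonane (9-BBN), THF, rt; then aq Cs2CO3, 5, Pd(dppf)Cl2, AsPh3, DMF, rt → 40 °C
Reagents that add atoms: none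
Why: 9-BBN adds to the monosubstituted alkene of the diene at its terminal carbon (trisubstituted alkenes and the silylated alkyne react much more slowly), and the primary alkylborane undergoes B-alkyl Suzuki–Miyaura coupling with the α-bromo enal, an electron-poor alkenyl bromide that adds readily to zerovalent palladium; aqueous base destroys residual B–H before the aldehyde is introduced.

**Step 10**
Reactants: 16 (5E)-2-{1,3-bis[(tert-butyldimethylsilyl)oxy]propan-2-ylidene}-5-methyl-8-{(2R,3R)-2-methyl-3-[4-(trimethylsilyl)but-3-yn-1-yl]oxiran-2-yl}oct-5-enal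
Product: 17 (5E)-2-{1,3-bis[(tert-butyldimethylsilyl)oxy]propan-2-ylidene}-8-[(2R,3R)-3-(but-3-yn-1-yl)-2-methyloxiran-2-yl]-5-methyloct-5-enal
Conditions: K2CO3, MeOH, rt
Reagents that add atoms: none
Why: Methanolysis of the C(sp)–Si bond; primary silyl ethers, the epoxide and the non-enolisable enal are stable to these conditions.

**Step 11**
Reactants: 17 (5E)-2-{1,3-bis[(tert-butyldimethylsilyl)oxy]propan-2-ylidene}-8-[(2R,3R)-3-(but-3-yn-1-yl)-2-methyloxiran-2-yl]-5-methyloct-5-enal
Product: 18 (2R,3E,7R,8R,11E)-16,17-bis[(tert-butyldimethylsilyl)oxy]-7,8-epoxycembra-1(15),3,11-trien-2-ol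
Conditions: Ni(cod)2 (20 mol %), (4R,5R)-1,3-bis(2-methylphenyl)-4,5-diphenyl-4,5-dihydroimidazolium tetrafluoroborate (20 mol %), KOt-Bu (20 mol %), Zn(CH3)2 (3 equiv), THF/toluene, rt, syringe-pump addition of 17 to 0.005 M; aq NH4Cl
Reagents that add atoms: dimethylzinc, C[Zn]C
Why: Proposed new method: zerovalent nickel carrying the carbene binds aldehyde C2 and the terminal alkyne and couples them oxidatively to an oxanickelacyclopentene (O–Ni–C4=C3–C2); Zn(CH3)2 then transmetalates at nickel and C4–CH3 reductive elimination returns zerovalent nickel, so C2 and methyl are delivered syn and the C3=C4 alkene is E. The closest known reactions are the Ni(cod)2-catalysed alkylative cyclisation of ynals with organozincs to five- and six-membered rings and the Ni(cod)2/carbene-catalysed reductive macrocyclisation of ynals with silanes; their combination on a 14-membered ring is new. The 14-membered carbocycle closes in the endo mode, with both alkyne carbons becoming ring members, because with a small carbene the alkyne hydrogen and not the tether faces the aldehyde substituent in the metallacycle. The only new stereocentre, C2, is set by the C2-symmetric chiral carbene on nickel, which selects the aldehyde face during oxidative cyclisation; the distant epoxide is expected to give little bias. The step needs 1,2-coupling at the aldehyde and not conjugate coupling of the enal, which the fully substituted β-carbon C15 secures, and ring closure in preference to oligomerisation, which slow addition at high dilution secures. Methyl has no β-hydrogen, so hydride transfer in place of methylation cannot occur, and the epoxide, the silyl ethers and the C11=C12 alkene are inert to zerovalent nickel and Zn(CH3)2 at room temperature.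

**Step 12**
Reactants: 18 (2R,3E,7R,8R,11E)-16,17-bis[(tert-butyldimethylsilyl)oxy]-7,8-epoxycembra-1(15),3,11-trien-2-ol
Product: 19 (2R,3E,7R,8R,11E)-7,8-epoxycembra-1(15),3,11-triene-2,16,17-triol
Conditions: Bu4NF, THF, 0 °C → rt
Reagents that add atoms: none
Why: Fluoride cleaves both Si–O bonds under non-acidic conditions, which the epoxide and the doubly allylic alcohol tolerate.

**Step 13**
Reactants: 19 (2R,3E,7R,8R,11E)-7,8-epoxycembra-1(15),3,11-triene-2,16,17-triol
Product: 22 lobophynin B [(2R,3E,7R,8R,11E)-2,16:7,8-diepoxycembra-1(15),3,11-trien-17-yl acetate], via bis-mesylate 20 (not isolated), via dihydrofuran mesylate 21 (not isolated)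
Conditions: (CH3SO2)2O (2.1 equiv), i-Pr2NEt, CH2Cl2, −40 °C → rt; then CsOAc, 18-crown-6, DMF, rt
Reagents that add atoms: cesium acetate, CC(=O)[O-].[Cs+]
Why: The two primary allylic hydroxyls are sulfonylated faster than the hindered secondary one; the C2 hydroxyl then displaces the mesylate of the only arm it can reach (cis to C2, 5-exo-tet ring closure) with retention at C2 because its C–O bond is not broken. Acetate then displaces the remaining primary allylic mesylate by SN2, the SN2′ position C1 being fully substituted.

## Compound list

1 | 1,3-dihydroxyacetone (commercial as its dimer) | OCC(=O)CO | starting material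
2 | 1,3-bis[(tert-butyldimethylsilyl)oxy]propan-2-one | CC(C)(C)[Si](C)(C)OCC(=O)CO[Si](C)(C)C(C)(C)C | intermediate
3 | 1,1-dibromo-3-[(tert-butyldimethylsilyl)oxy]-2-{[(tert-butyldimethylsilyl)oxy]methyl}prop-1-ene | CC(C)(C)[Si](C)(C)OCC(CO[Si](C)(C)C(C)(C)C)=C(Br)Br | intermediate
4 | 1-bromo-3-[(tert-butyldimethylsilyl)oxy]-2-{[(tert-butyldimethylsilyl)oxy]methyl}prop-1-en-1-yllithium | CC(C)(C)[Si](C)(C)OCC(CO[Si](C)(C)C(C)(C)C)=C([Li])Br | intermediate
5 | 2-bromo-4-[(tert-butyldimethylsilyl)oxy]-3-{[(tert-butyldimethylsilyl)oxy]methyl}but-2-enal | CC(C)(C)[Si](C)(C)OCC(CO[Si](C)(C)C(C)(C)C)=C(Br)C=O | intermediate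
6 | geranyl acetate, (2E)-3,7-dimethylocta-2,6-dien-1-yl acetate | CC(C)=CCC/C(C)=C/COC(C)=O | starting material
7 | (2E,6E)-8-hydroxy-3,7-dimethylocta-2,6-dien-1-yl acetate | OC/C(C)=C/CC/C(C)=C/COC(C)=O | intermediate
8 | (2E,6E)-3,7-dimethyl-8-oxoocta-2,6-dien-1-yl acetate | O=C/C(C)=C/CC/C(C)=C/COC(C)=O | intermediate
9 | (2E,6E)-3,7-dimethylnona-2,6,8-trien-1-yl acetate | C=C/C(C)=C/CC/C(C)=C/COC(C)=O | intermediate
10 | (2E,6E)-3,7-dimethylnona-2,6,8-trien-1-ol | C=C/C(C)=C/CC/C(C)=C/CO | intermediate
11 | {(2R,3R)-3-methyl-3-[(3E)-4-methylhexa-3,5-dien-1-yl]oxiran-2-yl}methanol | C=C/C(C)=C/CC[C@@]1(C)O[C@@H]1CO | intermediate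
12 | 1-(trimethylsilyl)propyne | CC#C[Si](C)(C)C | starting material
13 | {(2R,3R)-3-methyl-3-[(3E)-4-methylhexa-3,5-dien-1-yl]oxiran-2-yl}methyl trifluoromethanesulfonate | C=C/C(C)=C/CC[C@@]1(C)O[C@@H]1COS(=O)(=O)C(F)(F)F | intermediate
14 | trimethyl(4-{(2R,3R)-3-methyl-3-[(3E)-4-methylhexa-3,5-dien-1-yl]oxiran-2-yl}but-1-yn-1-yl)silane | C=C/C(C)=C/CC[C@@]1(C)O[C@@H]1CCC#C[Si](C)(C)C | intermediate
15 | 9-{(3E)-3-methyl-6-[(2R,3R)-2-methyl-3-[4-(trimethylsilyl)but-3-yn-1-yl]oxiran-2-yl]hex-3-en-1-yl}-9-borabicyclo[3.3.1]nonane | B1(C2CCCC1CCC2)CC/C(C)=C/CC[C@@]3(C)O[C@@H]3CCC#C[Si](C)(C)C | intermediate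
16 | (5E)-2-{1,3-bis[(tert-butyldimethylsilyl)oxy]propan-2-ylidene}-5-methyl-8-{(2R,3R)-2-methyl-3-[4-(trimethylsilyl)but-3-yn-1-yl]oxiran-2-yl}oct-5-enal | CC(C)(C)[Si](C)(C)OCC(CO[Si](C)(C)C(C)(C)C)=C(C=O)CC/C(C)=C/CC[C@@]1(C)O[C@@H]1CCC#C[Si](C)(C)C | intermediate
17 | (5E)-2-{1,3-bis[(tert-butyldimethylsilyl)oxy]propan-2-ylidene}-8-[(2R,3R)-3-(but-3-yn-1-yl)-2-methyloxiran-2-yl]-5-methyloct-5-enal | CC(C)(C)[Si](C)(C)OCC(CO[Si](C)(C)C(C)(C)C)=C(C=O)CC/C(C)=C/CC[C@@]1(C)O[C@@H]1CCC#C | intermediate
18 | (2R,3E,7R,8R,11E)-16,17-bis[(tert-butyldimethylsilyl)oxy]-7,8-epoxycembra-1(15),3,11-trien-2-ol | CC(C)(C)[Si](C)(C)OCC(CO[Si](C)(C)C(C)(C)C)=C1CC/C(C)=C/CC[C@@]2(C)O[C@@H]2CC/C(C)=C/[C@H]1O | intermediate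
19 | (2R,3E,7R,8R,11E)-7,8-epoxycembra-1(15),3,11-triene-2,16,17-triol | OCC(CO)=C1CC/C(C)=C/CC[C@@]2(C)O[C@@H]2CC/C(C)=C/[C@H]1O | intermediate
20 | (2R,3E,7R,8R,11E)-7,8-epoxy-2-hydroxycembra-1(15),3,11-triene-16,17-diyl dimethanesulfonate | CS(=O)(=O)OCC(COS(C)(=O)=O)=C1CC/C(C)=C/CC[C@@]2(C)O[C@@H]2CC/C(C)=C/[C@H]1O | intermediate
21 | (2R,3E,7R,8R,11E)-2,16:7,8-diepoxycembra-1(15),3,11-trien-17-yl methanesulfonate | CS(=O)(=O)OCC1=C2CC/C(C)=C/CC[C@@]3(C)O[C@@H]3CC/C(C)=C/[C@H]2OC1 | intermediate
22 | lobophynin B, (2R,3E,7R,8R,11E)-2,16:7,8-diepoxycembra-1(15),3,11-trien-17-yl acetate | CC(=O)OCC1=C2CC/C(C)=C/CC[C@@]3(C)O[C@@H]3CC/C(C)=C/[C@H]2OC1 | target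

## Step count and least certain steps

Total step count: 13. Longest linear sequence: 10 steps (6 to 22, steps 4–13); the three-step preparation of 5 (steps 1–3) joins at step 9.

**Step 11 (key step).** The most likely failures are insufficient discrimination of the two aldehyde faces by the carbene ligand and loss of endo regiocontrol or of methyl transfer, with alkyne oligomerisation taking over; none of these has a direct precedent on a macrocycle.
The fallback uses known reactions only, sets out from 17 and returns at 18.
- N-Iodosuccinimide with catalytic AgNO3 in acetone converts the terminal alkyne into the iodoalkyne F1.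
- CrCl2 with catalytic NiCl2 in THF at high dilution (Nozaki–Hiyama–Kishi alkynylation) closes the ring to the macrocyclic propargylic alcohol F2 as a mixture at C2.
- MnO2 gives the ynone F3.
- Corey–Bakshi–Shibata reduction with (S)-1-methyl-3,3-diphenyltetrahydro-1H,3H-pyrrolo[1,2-c][1,3,2]oxazaborole and catecholborane at −78 °C should give the (2R)-propargylic alcohol F4. The linear alkynyl arm is the small group and the fully substituted alkenyl arm the large one, a clearer distinction than a cross-conjugated dienone would offer.
- NaAlH2(OCH2CH2OCH3)2 in THF adds hydride to C3 and aluminium to C4 trans across the alkyne under direction by the C2 alkoxide, and iodine then gives the (3Z)-4-iodo allylic alcohol F5.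
- Pd(PPh3)4 with CH3ZnCl replaces iodine by methyl with retention and gives 18 with C18 cis to C2.

**Step 9.** Oxidative addition and transmetalation at the tetrasubstituted bromoenal may be slow, so that protodeboronation of 15 and reduction of the aldehyde by residual B–H compete; a small part of the silylated alkyne may also be hydroborated during the slow diene hydroboration.
The fallback sets out from 14 and 3 and returns at 16. Alkylborane 15 is coupled (Pd(dppf)Cl2, AsPh3, Cs2CO3) with an excess of dibromoalkene 3, whose two bromines are equivalent, to give the alkenyl bromide F6, so that no aldehyde is present during the coupling. t-BuLi in THF at −78 °C followed by DMF then introduces the formyl group and gives 16.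

**Step 13.** The doubly allylic C2 hydroxyl may be sulfonylated and ionise, or acetate may capture the cis arm before the ring has closed.
The fallback sets out from 19 and returns at 22. Mitsunobu cyclodehydration (PPh3, diisopropyl azodicarboxylate, THF, 0 °C) activates a primary hydroxyl, and only the arm cis to C2 can be closed by the C2 oxygen, giving the hydroxymethyl dihydrofuran F7 without any sulfonate. Ac2O in pyridine then acetylates the remaining primary alcohol to 22.

**Step 3** (and step 2, which it depends on). The bromo(lithio)alkene 4 may be lost by α-elimination and rearrangement to an alkyne before it is formylated, or the olefination of ketone 2 may be sluggish.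
The fallback sets out from 2 and returns at 5. Horner–Wadsworth–Emmons reaction with triethyl phosphonoacetate and NaH gives the ester F8. i-Bu2AlH at −78 °C gives the allylic alcohol F9 and MnO2 the enal F10. Bromine addition followed by Et3N (loss of HBr through the acidic α-hydrogen) gives 5.

## Further compounds

F1 | step 11 | (5E)-2-{1,3-bis[(tert-butyldimethylsilyl)oxy]propan-2-ylidene}-8-[(2R,3R)-3-(4-iodobut-3-yn-1-yl)-2-methyloxiran-2-yl]-5-methyloct-5-enal | CC(C)(C)[Si](C)(C)OCC(CO[Si](C)(C)C(C)(C)C)=C(C=O)CC/C(C)=C/CC[C@@]1(C)O[C@@H]1CCC#CI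
F2 | step 11 | (7R,8R,11E)-16,17-bis[(tert-butyldimethylsilyl)oxy]-7,8-epoxy-18-norcembra-1(15),11-dien-3-yn-2-ol (both C2 epimers) | CC(C)(C)[Si](C)(C)OCC(CO[Si](C)(C)C(C)(C)C)=C1CC/C(C)=C/CC[C@@]2(C)O[C@@H]2CCC#CC1O
F3 | step 11 | (7R,8R,11E)-16,17-bis[(tert-butyldimethylsilyl)oxy]-7,8-epoxy-18-norcembra-1(15),11-dien-3-yn-2-one | CC(C)(C)[Si](C)(C)OCC(CO[Si](C)(C)C(C)(C)C)=C1CC/C(C)=C/CC[C@@]2(C)O[C@@H]2CCC#CC1=O
F4 | step 11 | (2R,7R,8R,11E)-16,17-bis[(tert-butyldimethylsilyl)oxy]-7,8-epoxy-18-norcembra-1(15),11-dien-3-yn-2-ol | CC(C)(C)[Si](C)(C)OCC(CO[Si](C)(C)C(C)(C)C)=C1CC/C(C)=C/CC[C@@]2(C)O[C@@H]2CCC#C[C@H]1O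
F5 | step 11 | (2R,3Z,7R,8R,11E)-16,17-bis[(tert-butyldimethylsilyl)oxy]-7,8-epoxy-4-iodo-18-norcembra-1(15),3,11-trien-2-ol | CC(C)(C)[Si](C)(C)OCC(CO[Si](C)(C)C(C)(C)C)=C1CC/C(C)=C/CC[C@@]2(C)O[C@@H]2CC/C(I)=C/[C@H]1O
F6 | step 9 | alkenyl bromide corresponding to 16 with bromine on C1 in place of the formyl group | CC(C)(C)[Si](C)(C)OCC(CO[Si](C)(C)C(C)(C)C)=C(Br)CC/C(C)=C/CC[C@@]1(C)O[C@@H]1CCC#C[Si](C)(C)C
F7 | step 13 | (2R,3E,7R,8R,11E)-2,16:7,8-diepoxycembra-1(15),3,11-trien-17-ol | OCC1=C2CC/C(C)=C/CC[C@@]3(C)O[C@@H]3CC/C(C)=C/[C@H]2OC1
F8 | step 3 | ethyl 4-[(tert-butyldimethylsilyl)oxy]-3-{[(tert-butyldimethylsilyl)oxy]methyl}but-2-enoate | CCOC(=O)C=C(CO[Si](C)(C)C(C)(C)C)CO[Si](C)(C)C(C)(C)C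
F9 | step 3 | 4-[(tert-butyldimethylsilyl)oxy]-3-{[(tert-butyldimethylsilyl)oxy]methyl}but-2-en-1-ol | OCC=C(CO[Si](C)(C)C(C)(C)C)CO[Si](C)(C)C(C)(C)C
F10 | step 3 | 4-[(tert-butyldimethylsilyl)oxy]-3-{[(tert-butyldimethylsilyl)oxy]methyl}but-2-enal | O=CC=C(CO[Si](C)(C)C(C)(C)C)CO[Si](C)(C)C(C)(C)C
A1 | alternative 1 | methyl (2R,3E,7R,8R,11E)-2,16:7,8-diepoxycembra-1(15),3,11-trien-17-oate | COC(=O)C1=C2CC/C(C)=C/CC[C@@]3(C)O[C@@H]3CC/C(C)=C/[C@H]2OC1
A2 | alternative 1 | (2R,3E,7R,8R,11E)-7,8-epoxy-17-norcembra-1(15),3,11,15-tetraen-2-ol (macrocyclic allenol, C1=C15=C16) | C=C=C1CC/C(C)=C/CC[C@@]2(C)O[C@@H]2CC/C(C)=C/[C@H]1O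
A3 | alternative 2 | (2R,3E,7R,8R,11E)-17-[(tert-butyldimethylsilyl)oxy]-2,16:7,8-diepoxy-10-(phenylsulfonyl)cembra-1(15),3,11-triene (either C10 epimer) | CC(C)(C)[Si](C)(C)OCC1=C2CC/C(C)=C/C(S(=O)(=O)c3ccccc3)C[C@@]4(C)O[C@@H]4CC/C(C)=C/[C@H]2OC1
A4 | alternative 2 | 9,10-seco iodide–sulfone: the (2R)-dihydrofuran with the C3–C9 chain ending in the epoxy iodide (C9), the C14–C10 chain ending in the allylic phenyl sulfone (C10), and C17 as silyl ether | IC[C@@]1(C)O[C@@H]1CC/C(C)=C/[C@H]2OCC(CO[Si](C)(C)C(C)(C)C)=C2CC/C(C)=C/CS(=O)(=O)c1ccccc1
A5 | alternative 3 | (2R,3E,7R,8R,11E)-17-[(tert-butyldimethylsilyl)oxy]-7,8-epoxycembra-1(15),3,11-trien-16,2-olide (macrocyclic butenolide) | CC(C)(C)[Si](C)(C)OCC1=C2CC/C(C)=C/CC[C@@]3(C)O[C@@H]3CC/C(C)=C/[C@H]2OC1=O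
A6 | alternative 3 | 1,14-seco iodobutenolide: butenolide (C16 carbonyl) with iodine on C1, CH2OSi on C15 and, on C2 (R), the C3–C14 chain ending in the C11=C12–C13=C14 diene | C=C/C(C)=C/CC[C@@]1(C)O[C@@H]1CC/C(C)=C/[C@H]2OC(=O)C(CO[Si](C)(C)C(C)(C)C)=C2I
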